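**Retrosynthetic overview**

- 10 ⇒ 8: the (E)-3-hydroxyprop-1-enyl chain on ring A (the arene fused to the dioxane) is taken back to a formyl group (Horner–Wadsworth–Emmons olefination, then i-Bu2AlH).
- 8 ⇒ 7: ring C (the dioxane; the only ring built, and built last) is opened at the aryl ether bond between O-b, the oxygen on the CH3-bearing carbon C-b, and the ring A carbon next to the OCH3-bearing carbon; forward, this bond closes ring C by intramolecular O-arylation of the C–Br bond at that carbon.
- 7 ⇒ 6 + 4: the benzylic ether bond between O-a (the phenol oxygen of ring A) and C-a (the carbon bearing ring B, the 3,4,5-trimethoxyphenyl group) comes from opening of cis-epoxide 4 by the phenoxide of 6 with inversion; opening and ring closure run in one flask, so two simple fragments should give the complete trans-dioxane core.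
- 4 ⇒ 3 ⇒ 1 + 2: both stereocentres are set by Jacobsen–Katsuki epoxidation of a Z-propenylarene made by Suzuki–Miyaura coupling; 6 ⇒ 5 by one O-demethylation.
- Enabling feature: the bromo carbon of ring A lies ortho to the phenol carbon, so the chain O-a–C-a–C-b–O-b reaches it through a six-membered ring, and para to the formyl carbon; with the side chain held as CHO, this C–Br bond is the only carbon–halogen bond and is activated, whereas the phenol carbon (meta to CHO) resists ipso attack, so the two dioxane oxygens cannot change places.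

Key step: step 4

Remark: 1, 2 and 5 are taken as purchasable; should phenol 6 itself be purchasable, step 3 falls away.

Step 1
Reactants: 1 5-bromo-1,2,3-trimethoxybenzene; 2 (Z)-prop-1-en-1-ylboronic acid
Product: 3 1,2,3-trimethoxy-5-[(Z)-prop-1-en-1-yl]benzene
Conditions: Pd(PPh3)4 (cat.), K2CO3, 1,4-dioxane/H2O, 80 °C
Reagents that add atoms: none
Why: Suzuki–Miyaura coupling of an aryl bromide with an alkenylboronic acid; transmetalation and reductive elimination proceed with retention of alkene geometry, so the Z-propenyl unit should be transferred intact, and no stereocentre is formed.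

Step 2
Reactants: 3 1,2,3-trimethoxy-5-[(Z)-prop-1-en-1-yl]benzene
Product: 4 (2R,3S)-2-methyl-3-(3,4,5-trimethoxyphenyl)oxirane
Conditions: (S,S)-(salen)MnCl (cat.; salen = dianion of N,N'-bis(3,5-di-tert-butylsalicylidene)cyclohexane-1,2-diamine), NaOCl (aq., pH 11), 4-phenylpyridine N-oxide, CH2Cl2, 0 °C
Reagents that add atoms: sodium hypochlorite, [Na+].[O-]Cl
Why: Jacobsen–Katsuki epoxidation, for which aryl-conjugated cis-disubstituted alkenes are the best substrate class; both stereocentres are set together by catalyst-controlled oxygen transfer to one face of the Z-alkene, the (S,S) catalyst being the enantiomer expected to give the cis-epoxide with an S benzylic carbon.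

Step 3
Reactants: 5 4-bromo-3,5-dimethoxybenzaldehyde
Product: 6 4-bromo-3-hydroxy-5-methoxybenzaldehyde
Conditions: BBr3, CH2Cl2, −78 to 0 °C; then H2O
Reagents that add atoms: none
Why: Lewis acid ether cleavage (BBr3 O-demethylation); the two methoxy groups of 5 are equivalent, so limiting the reagent should give the mono-phenol as main product, with 5 and the diphenol separable, and no stereocentre is involved.

Step 4
Reactants: 6 4-bromo-3-hydroxy-5-methoxybenzaldehyde; 4 (2R,3S)-2-methyl-3-(3,4,5-trimethoxyphenyl)oxirane
Product: 8 (2R,3R)-8-methoxy-2-methyl-3-(3,4,5-trimethoxyphenyl)-2,3-dihydro-1,4-benzodioxine-6-carbaldehyde, via bromoaryl ether alcohol 7 (not isolated)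
Conditions: Cs2CO3, DMF, 80 °C; then CuI (cat.), 1,10-phenanthroline, 110 °C, same flask, N2
Reagents that add atoms: none
Why: Cs2CO3 turns 6 into its phenoxide, which opens cis-epoxide 4 by SN2 attack at the benzylic carbon C-a to give alcohol 7 as its cesium alkoxide, and the alkoxide oxygen O-b then replaces bromide on the bromo carbon of ring A by CuI/phenanthroline-mediated Ullmann-type O-arylation, an uncatalysed addition–elimination (SNAr) path being open as well because this carbon is para to the formyl group. The closest known reaction type is the copper-catalysed tandem epoxide ring-opening/intramolecular C–O coupling of 2-halophenols, an established entry to 2,3-dihydro-1,4-benzodioxines. Ring C closes as a six-membered ring (6-exo-trig in the addition–elimination picture), O-b attacking the sp2 bromo carbon that it reaches through C-b, C-a, O-a and the phenol carbon. C-a becomes R by stereospecific inversion of the S-configured epoxide carbon (substrate control, no external chiral agent), and C-b keeps the R configuration it had in 4, so the cis-epoxide should map onto the trans-dioxane. The step needs attack at C-a and not at C-b, which is secured by benzylic activation by ring B in an epoxide whose two carbons are otherwise equally substituted, and it needs closure at the bromo carbon only, which is secured by the single C–Br bond para to CHO while the phenol carbon, meta to CHO, is not prone to ipso attack.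

Step 5
Reactants: 8 (2R,3R)-8-methoxy-2-methyl-3-(3,4,5-trimethoxyphenyl)-2,3-dihydro-1,4-benzodioxine-6-carbaldehyde
Product: 9 ethyl (E)-3-[(2R,3R)-8-methoxy-2-methyl-3-(3,4,5-trimethoxyphenyl)-2,3-dihydro-1,4-benzodioxin-6-yl]prop-2-enoate
Conditions: (EtO)2P(O)CH2CO2Et, NaH, THF, 0 °C to rt
Reagents that add atoms: triethyl phosphonoacetate, CCOC(=O)CP(=O)(OCC)OCC
Why: Horner–Wadsworth–Emmons olefination of an aromatic aldehyde with a stabilised phosphonate anion should give the E-enoate, and the two stereocentres, neither of which is acidic, are untouched.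

Step 6
Reactants: 9 ethyl (E)-3-[(2R,3R)-8-methoxy-2-methyl-3-(3,4,5-trimethoxyphenyl)-2,3-dihydro-1,4-benzodioxin-6-yl]prop-2-enoate
Product: 10 (E)-3-[(2R,3R)-8-methoxy-2-methyl-3-(3,4,5-trimethoxyphenyl)-2,3-dihydro-1,4-benzodioxin-6-yl]prop-2-en-1-ol
Conditions: i-Bu2AlH, CH2Cl2, −78 °C; then aq. KNaC4H4O6
Reagents that add atoms: none
Why: 1,2-Reduction of an α,β-unsaturated ester by i-Bu2AlH at low temperature should give the E-allylic alcohol without touching the alkene, the aryl ethers or the stereocentres.

**Compound list**

1 | 5-bromo-1,2,3-trimethoxybenzene | COc1cc(Br)cc(OC)c1OC | starting material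
2 | (Z)-prop-1-en-1-ylboronic acid | C/C=C\B(O)O | starting material
3 | 1,2,3-trimethoxy-5-[(Z)-prop-1-en-1-yl]benzene | C/C=C\c1cc(OC)c(OC)c(OC)c1 | intermediate
4 | (2R,3S)-2-methyl-3-(3,4,5-trimethoxyphenyl)oxirane (cis) | C[C@H]1O[C@H]1c1cc(OC)c(OC)c(OC)c1 | intermediate
5 | 4-bromo-3,5-dimethoxybenzaldehyde | O=Cc1cc(OC)c(Br)c(OC)c1 | starting material
6 | 4-bromo-3-hydroxy-5-methoxybenzaldehyde | O=Cc1cc(O)c(Br)c(OC)c1 | intermediate
7 | 4-bromo-3-{[(1R,2R)-2-hydroxy-1-(3,4,5-trimethoxyphenyl)propyl]oxy}-5-methoxybenzaldehyde (present in the flask as its cesium alkoxide) | COc1cc([C@@H](Oc2cc(C=O)cc(OC)c2Br)[C@H](O)C)cc(OC)c1OC | intermediate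
8 | (2R,3R)-8-methoxy-2-methyl-3-(3,4,5-trimethoxyphenyl)-2,3-dihydro-1,4-benzodioxine-6-carbaldehyde | COc1cc([C@H]2Oc3cc(C=O)cc(OC)c3O[C@@H]2C)cc(OC)c1OC | intermediate
9 | ethyl (E)-3-[(2R,3R)-8-methoxy-2-methyl-3-(3,4,5-trimethoxyphenyl)-2,3-dihydro-1,4-benzodioxin-6-yl]prop-2-enoate | COc1cc([C@H]2Oc3cc(/C=C/C(=O)OCC)cc(OC)c3O[C@@H]2C)cc(OC)c1OC | intermediate
10 | (E)-3-[(2R,3R)-8-methoxy-2-methyl-3-(3,4,5-trimethoxyphenyl)-2,3-dihydro-1,4-benzodioxin-6-yl]prop-2-en-1-ol | COc1cc([C@H]2Oc3cc(/C=C/CO)cc(OC)c3O[C@@H]2C)cc(OC)c1OC | target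

Total step count: 6. Longest linear sequence: 5 steps (steps 1, 2, 4, 5, 6).

**Steps most likely to fail: step 4, step 2, step 1**

Step 4. The phenoxide may attack the CH3-bearing epoxide carbon in part, which would lead to the regioisomeric dioxane. It may also open the benzylic carbon with some ionisation, so that inversion is incomplete. The hindered, doubly ortho-substituted bromide may close slowly, letting the alkoxide revert or oligomerise. The fallback sets out from 1 and 6 and comes back at 8; it fixes regiochemistry and configuration by a Mitsunobu inversion instead of an epoxide opening. Commercial methyl (R)-lactate is silylated (TBSCl, imidazole, DMF) to methyl (R)-2-[(tert-butyldimethylsilyl)oxy]propanoate F1, which is reduced (i-Bu2AlH, CH2Cl2, −78 °C) to (R)-2-[(tert-butyldimethylsilyl)oxy]propanal F2. Bromide 1 is converted (n-BuLi, THF, −78 °C) into 3,4,5-trimethoxyphenyllithium F3, whose Felkin–Anh addition to F2 should give the anti alcohol (1S,2R)-2-[(tert-butyldimethylsilyl)oxy]-1-(3,4,5-trimethoxyphenyl)propan-1-ol F4, the minor syn isomer being removed by chromatography. Mitsunobu etherification of F4 with phenol 6 (PPh3, DIAD, THF, 0 °C) should invert the benzylic carbon and give 4-bromo-3-{[(1R,2R)-2-[(tert-butyldimethylsilyl)oxy]-1-(3,4,5-trimethoxyphenyl)propyl]oxy}-5-methoxybenzaldehyde F5. Bu4NF in THF then frees alcohol 7, now isolated, and palladium-catalysed intramolecular C–O coupling (Pd(OAc)2, 2-(di-tert-butylphosphino)-1,1'-binaphthyl, Cs2CO3, toluene, 70 °C) closes ring C to 8.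

Step 2. Oxygen transfer from the manganese oxo species passes through a radical intermediate in which the C–C bond can rotate before ring closure, so trans-epoxide may leak in and end as the cis-dioxane. Facial selection may also be incomplete for this electron-rich arene, which would carry the minor enantiomer forward. One recrystallisation of 8 or 9 is planned in any case. The fallback sets out from 1 and comes back at 4; it takes the CH3-bearing stereocentre from the chiral pool. Bromide 1 and Mg in THF give 3,4,5-trimethoxyphenylmagnesium bromide F6, which is added to commercial (S)-N,N-dimethyllactamide, pre-deprotonated with i-PrMgCl, to give after NH4Cl work-up (S)-2-hydroxy-1-(3,4,5-trimethoxyphenyl)propan-1-one F7. TsCl and pyridine give (S)-1-oxo-1-(3,4,5-trimethoxyphenyl)propan-2-yl 4-methylbenzenesulfonate F8. Felkin–Anh-controlled hydride reduction (NaBH4, MeOH, −40 °C) should give the syn alcohol (1S,2S)-1-hydroxy-1-(3,4,5-trimethoxyphenyl)propan-2-yl 4-methylbenzenesulfonate F9, and K2CO3 in MeOH closes the oxirane with inversion at the sulfonate carbon to give 4.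

Step 1. The Z geometry may erode through Pd–H addition/elimination on the product or through partly isomerised or protodeboronated boronic acid. Any E-alkene would be carried into the trans-epoxide. The fallback sets out from 1 and comes back at 3; it builds the Z-alkene by syn-hydrogenation instead of by transfer of a preformed alkenyl group. Sonogashira coupling of 1 with propyne (Pd(PPh3)2Cl2, CuI, Et3N, 50 °C) gives 1,2,3-trimethoxy-5-(prop-1-yn-1-yl)benzene F10, and semi-hydrogenation (H2, Pd/CaCO3 poisoned with Pb(OAc)2, quinoline, EtOAc) gives 3.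

Further compounds
F1 | step 4 | methyl (R)-2-[(tert-butyldimethylsilyl)oxy]propanoate | C[C@@H](O[Si](C)(C)C(C)(C)C)C(=O)OC
F2 | step 4 | (R)-2-[(tert-butyldimethylsilyl)oxy]propanal | C[C@@H](O[Si](C)(C)C(C)(C)C)C=O
F3 | step 4 | 3,4,5-trimethoxyphenyllithium | COc1cc([Li])cc(OC)c1OC
F4 | step 4 | (1S,2R)-2-[(tert-butyldimethylsilyl)oxy]-1-(3,4,5-trimethoxyphenyl)propan-1-ol | C[C@@H](O[Si](C)(C)C(C)(C)C)[C@@H](O)c1cc(OC)c(OC)c(OC)c1
F5 | step 4 | 4-bromo-3-{[(1R,2R)-2-[(tert-butyldimethylsilyl)oxy]-1-(3,4,5-trimethoxyphenyl)propyl]oxy}-5-methoxybenzaldehyde | COc1cc([C@@H](Oc2cc(C=O)cc(OC)c2Br)[C@H](O[Si](C)(C)C(C)(C)C)C)cc(OC)c1OC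
F6 | step 2 | 3,4,5-trimethoxyphenylmagnesium bromide | COc1cc([Mg]Br)cc(OC)c1OC
F7 | step 2 | (S)-2-hydroxy-1-(3,4,5-trimethoxyphenyl)propan-1-one | C[C@H](O)C(=O)c1cc(OC)c(OC)c(OC)c1
F8 | step 2 | (S)-1-oxo-1-(3,4,5-trimethoxyphenyl)propan-2-yl 4-methylbenzenesulfonate | C[C@H](OS(=O)(=O)c1ccc(C)cc1)C(=O)c1cc(OC)c(OC)c(OC)c1
F9 | step 2 | (1S,2S)-1-hydroxy-1-(3,4,5-trimethoxyphenyl)propan-2-yl 4-methylbenzenesulfonate | C[C@H](OS(=O)(=O)c1ccc(C)cc1)[C@@H](O)c1cc(OC)c(OC)c(OC)c1
F10 | step 1 | 1,2,3-trimethoxy-5-(prop-1-yn-1-yl)benzene | CC#Cc1cc(OC)c(OC)c(OC)c1
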